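**Plan**
1. Numbering used: saturated ring C1 (bears C20H2OAc), C2, C3, C4 (bears side chain C11(CH3)–C12–C13–C14=C15), ring fusion C4a/C8a, C6–CO2H, C8–OH.
2. Retrosynthesis: protecting groups and acetate first; then C12–C13 and the two C–S bonds of a temporary thiolane (C4–C11–C12–S–C3); then, in one operation, C1–C2 and C3–C4 ([4+2] of the o-xylylene C1=C8a–C4a=C4 with a two-carbon unit); last C4–C4a (aryl metal + aldehyde).
3. Enabling feature: C1 and C4 are benzylic carbons on adjacent positions of the benzoate ring; C1 carries a carboxyl-level carbon (C20) that can be lactonised onto C4–O (isochroman-3-one); C12 is a CH2 that can carry sulfur, so a vinyl sulfide (C3=C2) can be tethered to C11.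
4. Forward: the benzene ring is bought; the lactone ring is made, then opened through its enolate with dearomatisation to an o-quinodimethane, which closes the carbocycle and the thiolane together; sulfoxide prenylation completes the side chain and Raney nickel removes the sulfur.
5. Stereochemistry: C11 from (R)-3-bromo-2-methylpropan-1-ol; C4 from C11 through the tether and A(1,3) strain; C1 from the lactone, which forces C20 into the inward (Z) position of the diene so that suprafacial addition gives the 1,4-trans arrangement.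

Key step: step 10

Remark: centres that never reach the target (carbinol carbon of 14/15, sulfur-bearing ring-fusion carbon C3 of 18–23, sulfoxide sulfur, C12 of 23) are expected as mixtures or are of no consequence and are left unassigned in the SMILES.

Step 1
Reactants: 1 3-hydroxy-4-methylbenzoic acid
Product: 3 4-methyl-3-[(triisopropylsilyl)oxy]benzoic acid, via triisopropylsilyl ester 2 (not isolated)
Conditions: TIPSCl (2.2 equiv), imidazole, DMF, rt; then AcOH/THF/H2O, rt
Reagents that add atoms: triisopropylsilyl chloride CC(C)[Si](Cl)(C(C)C)C(C)C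
Why: Bis-silylation followed by selective hydrolysis of the labile silyl ester should leave the base-stable aryl TIPS ether.

Step 2
Reactants: 3 4-methyl-3-[(triisopropylsilyl)oxy]benzoic acid
Product: 4 2-(trimethylsilyl)ethyl 4-methyl-3-[(triisopropylsilyl)oxy]benzoate
Conditions: Me3SiCH2CH2OH, EDC·HCl, DMAP (cat.), CH2Cl2, rt
Reagents that add atoms: 2-(trimethylsilyl)ethanol C[Si](C)(C)CCO
Why: Steglich esterification installs a fluoride-labile ester that can later be removed together with the TIPS ether without touching the acetate.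

Step 3
Reactants: 4 2-(trimethylsilyl)ethyl 4-methyl-3-[(triisopropylsilyl)oxy]benzoate
Product: 5 2-(trimethylsilyl)ethyl 4-(bromomethyl)-3-[(triisopropylsilyl)oxy]benzoate
Conditions: NBS, AIBN (cat.), PhCF3, 80 °C
Reagents that add atoms: N-bromosuccinimide O=C1CCC(=O)N1Br
Why: Wohl–Ziegler bromination should take the only benzylic C–H position of the ester-deactivated ring.

Step 4
Reactants: 5 2-(trimethylsilyl)ethyl 4-(bromomethyl)-3-[(triisopropylsilyl)oxy]benzoate
Product: 6 2-{2-[(triisopropylsilyl)oxy]-4-{[2-(trimethylsilyl)ethoxy]carbonyl}phenyl}acetic acid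
Conditions: PdCl2(PPh3)2 (cat.), CO (1 atm), H2O, i-Pr2NEt, THF, 50 °C; acidic work-up
Reagents that add atoms: carbon monoxide [C-]#[O+]; water O
Why: Palladium-catalysed hydroxycarbonylation of a benzyl bromide adds C20 at the carboxyl oxidation level in one step.

Step 5
Reactants: 6 2-{2-[(triisopropylsilyl)oxy]-4-{[2-(trimethylsilyl)ethoxy]carbonyl}phenyl}acetic acid
Product: 7 2-{2-iodo-6-[(triisopropylsilyl)oxy]-4-{[2-(trimethylsilyl)ethoxy]carbonyl}phenyl}acetic acid
Conditions: Pd(OAc)2 (5 mol%), I2, PhI(OAc)2, DMF, 60 °C, dark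
Reagents that add atoms: iodine II
Why: Carboxylate-directed Pd(II) ortho-C–H iodination can reach only the single free ortho position (the other carries OTIPS), which is the future C4a.

Step 6
Reactants: 8 (2R)-3-bromo-2-methylpropan-1-ol
Product: 9 S-[(2R)-3-hydroxy-2-methylpropyl] ethanethioate
Conditions: KSAc, DMF, rt
Reagents that add atoms: potassium thioacetate CC(=O)[S-].[K+]
Why: SN2 displacement at the primary carbon introduces sulfur at the future C12 without touching the stereocentre (C11).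

Step 7
Reactants: 9 S-[(2R)-3-hydroxy-2-methylpropyl] ethanethioate
Product: 11 (2R)-3-(ethenylsulfanyl)-2-methylpropan-1-ol, via potassium thiolate 10 (not isolated)
Conditions: KOH, DMSO, acetylene (1 atm), rt to 40 °C
Reagents that add atoms: acetylene C#C
Why: Hydroxide cleaves the thioacetate and the thiolate adds to acetylene (Reppe-type vinylation), the alcohol being far less reactive under these mild conditions.

Step 8
Reactants: 11 (2R)-3-(ethenylsulfanyl)-2-methylpropan-1-ol
Product: 12 (2R)-3-(ethenylsulfanyl)-2-methylpropanal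
Conditions: SO3·pyridine, DMSO, i-Pr2NEt, CH2Cl2, 0 °C; used crude
Reagents that add atoms: none
Why: Parikh–Doering oxidation is mild enough to leave the vinyl sulfide and the α-stereocentre intact.

Step 9
Reactants: 7 2-{2-iodo-6-[(triisopropylsilyl)oxy]-4-{[2-(trimethylsilyl)ethoxy]carbonyl}phenyl}acetic acid; 12 (2R)-3-(ethenylsulfanyl)-2-methylpropanal
Product: 15 2-(trimethylsilyl)ethyl 1-[(2R)-1-(ethenylsulfanyl)propan-2-yl]-3-oxo-5-[(triisopropylsilyl)oxy]-3,4-dihydro-1H-2-benzopyran-7-carboxylate, via arylmagnesium carboxylate 13 (not isolated), via hydroxy acid 14 (not isolated)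
Conditions: MeMgCl (1.0 equiv) then i-PrMgCl·LiCl (1.1 equiv), THF, −30 °C; 12, −30 to 0 °C; aq. NH4Cl; then EDC·HCl, DMAP, CH2Cl2, rt
Reagents that add atoms: none
Why: Iodine–magnesium exchange on the magnesium carboxylate, addition to the aldehyde and Steglich lactonisation should give the isochroman-3-one; the carbinol configuration is irrelevant because it is erased in step 10.

Step 10
Reactants: 15 2-(trimethylsilyl)ethyl 1-[(2R)-1-(ethenylsulfanyl)propan-2-yl]-3-oxo-5-[(triisopropylsilyl)oxy]-3,4-dihydro-1H-2-benzopyran-7-carboxylate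
Product: 18 (1R,5R,9bS)-1-methyl-6-[(triisopropylsilyl)oxy]-8-{[2-(trimethylsilyl)ethoxy]carbonyl}-1,2,3a,4,5,9b-hexahydronaphtho[2,1-b]thiophene-5-carboxylic acid, via potassium lactone enolate 16 (not isolated), via o-quinodimethane carboxylate 17 (not isolated)
Conditions: KHMDS (1.1 equiv), 18-crown-6, toluene (0.005 M), −78 °C, then heat to 100 °C; 1 M HCl work-up
Reagents that add atoms: none
Why: Proposed new method: KHMDS removes the C1–H of lactone 15 to give enolate 16 (a 3-oxido-1H-isochromene), which should open by an anion-accelerated retro-6π (E1cB-type 1,4-) cleavage of the benzylic C4–O bond with dearomatisation of the benzoate ring to the o-quinodimethane carboxylate 17, and 17 is then trapped by an intramolecular Diels–Alder reaction with the tethered vinyl sulfide. The closest known reaction types are the base-induced 1,4-eliminations that generate o-xylylenes from o-alkylbenzyl ethers and ammonium salts (Hofmann type), the oxyanion-accelerated opening of benzocyclobutenols and the Tamura cycloaddition of homophthalic anhydride enolates, the new element being a lactone carboxylate as the internal leaving group. The carbocycle closes by suprafacial [4+2] bonding of C2 to C1 and of C3 to C4 (six-membered ring, type-1 intramolecular mode), and the thiolane C4–C11–C12–S–C3 closes with it as a fused five-membered ring through the three-atom tether. C4 is controlled by C11: with the side chain outward (E) the C11–H bond must eclipse the exocyclic double bond to avoid A(1,3) strain with C5–H, so CH3 and C12 lie on opposite faces and the dienophile, being attached to C12, can bond only on that face. C1 is controlled by the lactone: C20 was bonded to O–C4 and therefore emerges on the inward (Z) side of C1=C8a, where it has no hydrogen for a 1,5-shift and where reclosure merely regenerates 16, and suprafacial addition to this E,Z-diene places C20 trans to the side chain. The step needs outward rotation of the side chain on opening (steric), intramolecular trapping faster than bimolecular enolate chemistry or silyl transfer (high dilution, hindered TIPS and TMSE groups), and nothing at C3, whose configuration disappears when sulfur is removed.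

Step 11
Reactants: 18 tricyclic acid (tetralin C1–CO2H, thiolane fused across C3–C4)
Product: 19 2-(trimethylsilyl)ethyl (1R,5R,9bS)-5-(hydroxymethyl)-1-methyl-6-[(triisopropylsilyl)oxy]-1,2,3a,4,5,9b-hexahydronaphtho[2,1-b]thiophene-8-carboxylate
Conditions: BH3·SMe2 (excess), THF, 0 °C to rt; MeOH quench
Reagents that add atoms: none
Why: Borane reduces the carboxylic acid much faster than the aromatic ester, so C20 reaches the alcohol level, and removing the acidic C1–H site protects C1 from epimerisation in step 13.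

Step 12
Reactants: 19 tricyclic alcohol
Product: 20 2-(trimethylsilyl)ethyl (1R,5R,9bS)-5-(hydroxymethyl)-1-methyl-3-oxo-6-[(triisopropylsilyl)oxy]-1,2,3a,4,5,9b-hexahydro-3λ4-naphtho[2,1-b]thiophene-8-carboxylate (sulfoxide)
Conditions: NaIO4, MeOH/THF/H2O, 0 °C
Reagents that add atoms: sodium periodate [Na+].[O-]I(=O)(=O)=O
Why: Periodate oxidises a dialkyl sulfide to the sulfoxide without over-oxidation, which acidifies C12 yet keeps the sulfur removable by Raney nickel.

Step 13
Reactants: 20 sulfoxide; 21 1-bromo-3-methylbut-2-ene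
Product: 23 2-(trimethylsilyl)ethyl (1R,5R,9bS)-5-(hydroxymethyl)-1-methyl-2-(3-methylbut-2-en-1-yl)-3-oxo-6-[(triisopropylsilyl)oxy]-1,2,3a,4,5,9b-hexahydro-3λ4-naphtho[2,1-b]thiophene-8-carboxylate, via dilithio sulfoxide 22 (not isolated)
Conditions: LDA (2.2 equiv), THF, −78 °C; 21, −78 to −40 °C; sat. NH4Cl
Reagents that add atoms: none
Why: α-Sulfinyl carbanion alkylation should occur at the CH2 (C12) rather than at the ring-fusion CH (C3) and forms the C12–C13 bond, while the adjacent lithium alkoxide disfavours deprotonation at C1.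

Step 14
Reactants: 23 prenylated sulfoxide
Product: 24 2-(trimethylsilyl)ethyl (5R,8S)-5-(hydroxymethyl)-8-[(2S)-6-methylhept-5-en-2-yl]-4-[(triisopropylsilyl)oxy]-5,6,7,8-tetrahydronaphthalene-2-carboxylate
Conditions: Raney Ni (W-2, deactivated in acetone), EtOH, rt to 60 °C
Reagents that add atoms: none
Why: Raney nickel hydrogenolysis of both C–S bonds of the sulfoxide turns C3 and C12 into CH2, which erases the tether and all auxiliary centres.

Step 15
Reactants: 24 primary alcohol
Product: 25 2-(trimethylsilyl)ethyl (5R,8S)-5-(acetoxymethyl)-8-[(2S)-6-methylhept-5-en-2-yl]-4-[(triisopropylsilyl)oxy]-5,6,7,8-tetrahydronaphthalene-2-carboxylate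
Conditions: Ac2O, pyridine, DMAP (cat.), CH2Cl2, 0 °C to rt
Reagents that add atoms: acetic anhydride CC(=O)OC(C)=O
Why: Standard acetylation of the only free hydroxyl group.

Step 16
Reactants: 25 acetate
Product: 26 (5R,8S)-5-(acetoxymethyl)-4-hydroxy-8-[(2S)-6-methylhept-5-en-2-yl]-5,6,7,8-tetrahydronaphthalene-2-carboxylic acid (target)
Conditions: TBAF (3 equiv), AcOH (buffer), THF, 0 °C to rt; pH 3 work-up
Reagents that add atoms: none
Why: Fluoride cleaves the aryl TIPS ether and fragments the 2-(trimethylsilyl)ethyl ester in one operation under buffered conditions that an alkyl acetate and a trisubstituted alkene tolerate.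

**Compound list**
1 | 3-hydroxy-4-methylbenzoic acid | Cc1ccc(C(=O)O)cc1O | starting material
2 | triisopropylsilyl 4-methyl-3-[(triisopropylsilyl)oxy]benzoate | Cc1ccc(C(=O)O[Si](C(C)C)(C(C)C)C(C)C)cc1O[Si](C(C)C)(C(C)C)C(C)C | intermediate
3 | 4-methyl-3-[(triisopropylsilyl)oxy]benzoic acid | Cc1ccc(C(=O)O)cc1O[Si](C(C)C)(C(C)C)C(C)C | intermediate
4 | 2-(trimethylsilyl)ethyl 4-methyl-3-[(triisopropylsilyl)oxy]benzoate | Cc1ccc(C(=O)OCC[Si](C)(C)C)cc1O[Si](C(C)C)(C(C)C)C(C)C | intermediate
5 | 2-(trimethylsilyl)ethyl 4-(bromomethyl)-3-[(triisopropylsilyl)oxy]benzoate | BrCc1ccc(C(=O)OCC[Si](C)(C)C)cc1O[Si](C(C)C)(C(C)C)C(C)C | intermediate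
6 | 2-{2-[(triisopropylsilyl)oxy]-4-{[2-(trimethylsilyl)ethoxy]carbonyl}phenyl}acetic acid | OC(=O)Cc1ccc(C(=O)OCC[Si](C)(C)C)cc1O[Si](C(C)C)(C(C)C)C(C)C | intermediate
7 | 2-{2-iodo-6-[(triisopropylsilyl)oxy]-4-{[2-(trimethylsilyl)ethoxy]carbonyl}phenyl}acetic acid | OC(=O)Cc1c(I)cc(C(=O)OCC[Si](C)(C)C)cc1O[Si](C(C)C)(C(C)C)C(C)C | intermediate
8 | (2R)-3-bromo-2-methylpropan-1-ol | OC[C@@H](C)CBr | starting material
9 | S-[(2R)-3-hydroxy-2-methylpropyl] ethanethioate | OC[C@@H](C)CSC(C)=O | intermediate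
10 | potassium (2R)-3-hydroxy-2-methylpropane-1-thiolate | OC[C@@H](C)C[S-].[K+] | intermediate
11 | (2R)-3-(ethenylsulfanyl)-2-methylpropan-1-ol | OC[C@@H](C)CSC=C | intermediate
12 | (2R)-3-(ethenylsulfanyl)-2-methylpropanal | O=C[C@@H](C)CSC=C | intermediate
13 | chloromagnesium 2-[2-(chloromagnesio)-6-(triisopropylsilyloxy)-4-{[2-(trimethylsilyl)ethoxy]carbonyl}phenyl]acetate | Cl[Mg]OC(=O)Cc1c([Mg]Cl)cc(C(=O)OCC[Si](C)(C)C)cc1O[Si](C(C)C)(C(C)C)C(C)C | intermediate
14 | 2-{2-[(2R)-3-(ethenylsulfanyl)-1-hydroxy-2-methylpropyl]-6-[(triisopropylsilyl)oxy]-4-{[2-(trimethylsilyl)ethoxy]carbonyl}phenyl}acetic acid (carbinol epimers) | OC(=O)Cc1c(C(O)[C@@H](C)CSC=C)cc(C(=O)OCC[Si](C)(C)C)cc1O[Si](C(C)C)(C(C)C)C(C)C | intermediate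
15 | 2-(trimethylsilyl)ethyl 1-[(2R)-1-(ethenylsulfanyl)propan-2-yl]-3-oxo-5-[(triisopropylsilyl)oxy]-3,4-dihydro-1H-2-benzopyran-7-carboxylate (C-1 epimers) | O=C1Cc2c(cc(C(=O)OCC[Si](C)(C)C)cc2O[Si](C(C)C)(C(C)C)C(C)C)C(O1)[C@@H](C)CSC=C | intermediate
16 | potassium enolate of 15 (3-oxido-1H-isochromene) | [K+].[O-]C1=Cc2c(cc(C(=O)OCC[Si](C)(C)C)cc2O[Si](C(C)C)(C(C)C)C(C)C)C(O1)[C@@H](C)CSC=C | intermediate
17 | potassium o-quinodimethane carboxylate (C20 inward at C1, side chain outward at C4) | [K+].[O-]C(=O)/C=C1/C(O[Si](C(C)C)(C(C)C)C(C)C)=CC(C(=O)OCC[Si](C)(C)C)=C/C1=C\[C@@H](C)CSC=C | intermediate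
18 | (1R,5R,9bS)-1-methyl-6-[(triisopropylsilyl)oxy]-8-{[2-(trimethylsilyl)ethoxy]carbonyl}-1,2,3a,4,5,9b-hexahydronaphtho[2,1-b]thiophene-5-carboxylic acid (tetralin C1 acid with thiolane fused across C3–C4; C3 unassigned) | OC(=O)[C@@H]1CC2SC[C@H](C)[C@H]2c2cc(C(=O)OCC[Si](C)(C)C)cc(O[Si](C(C)C)(C(C)C)C(C)C)c21 | intermediate
19 | 2-(trimethylsilyl)ethyl (1R,5R,9bS)-5-(hydroxymethyl)-1-methyl-6-[(triisopropylsilyl)oxy]-1,2,3a,4,5,9b-hexahydronaphtho[2,1-b]thiophene-8-carboxylate | OC[C@@H]1CC2SC[C@H](C)[C@H]2c2cc(C(=O)OCC[Si](C)(C)C)cc(O[Si](C(C)C)(C(C)C)C(C)C)c21 | intermediate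
20 | S-oxide of 19 (sulfoxide, mixture at sulfur) | OC[C@@H]1CC2S(=O)C[C@H](C)[C@H]2c2cc(C(=O)OCC[Si](C)(C)C)cc(O[Si](C(C)C)(C(C)C)C(C)C)c21 | intermediate
21 | 1-bromo-3-methylbut-2-ene | CC(C)=CCBr | starting material
22 | O,C12-dilithio derivative of 20 | [Li]OC[C@@H]1CC2S(=O)C([Li])[C@H](C)[C@H]2c2cc(C(=O)OCC[Si](C)(C)C)cc(O[Si](C(C)C)(C(C)C)C(C)C)c21 | intermediate
23 | C12-(3-methylbut-2-en-1-yl) sulfoxide (2-prenyl derivative of 20) | OC[C@@H]1CC2S(=O)C(CC=C(C)C)[C@H](C)[C@H]2c2cc(C(=O)OCC[Si](C)(C)C)cc(O[Si](C(C)C)(C(C)C)C(C)C)c21 | intermediate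
24 | 2-(trimethylsilyl)ethyl (5R,8S)-5-(hydroxymethyl)-8-[(2S)-6-methylhept-5-en-2-yl]-4-[(triisopropylsilyl)oxy]-5,6,7,8-tetrahydronaphthalene-2-carboxylate | OC[C@@H]1CC[C@@H]([C@@H](C)CCC=C(C)C)c2cc(C(=O)OCC[Si](C)(C)C)cc(O[Si](C(C)C)(C(C)C)C(C)C)c21 | intermediate
25 | 2-(trimethylsilyl)ethyl (5R,8S)-5-(acetoxymethyl)-8-[(2S)-6-methylhept-5-en-2-yl]-4-[(triisopropylsilyl)oxy]-5,6,7,8-tetrahydronaphthalene-2-carboxylate | CC(=O)OC[C@@H]1CC[C@@H]([C@@H](C)CCC=C(C)C)c2cc(C(=O)OCC[Si](C)(C)C)cc(O[Si](C(C)C)(C(C)C)C(C)C)c21 | intermediate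
26 | (5R,8S)-5-(acetoxymethyl)-4-hydroxy-8-[(2S)-6-methylhept-5-en-2-yl]-5,6,7,8-tetrahydronaphthalene-2-carboxylic acid | CC(=O)OC[C@@H]1CC[C@@H]([C@@H](C)CCC=C(C)C)c2cc(C(=O)O)cc(O)c21 | target

**Step count and risks**
Total steps: 16. Longest linear sequence: 13 (steps 1–5 and 9–16).

1. Step 10 (proposed new method). The enolate may not open below the temperature at which silyl transfer from the aryl TIPS ether or intermolecular acylation sets in, or the diene may reclose or oligomerise faster than it is trapped. Fallback, from 14 back to 24, with the lactone lock given up and C1 corrected later by equilibration: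
   - Hydroxy acid 14 is intercepted before lactonisation and methylated (TMSCHN2) to hydroxy ester F1, which MsCl/Et3N/LiCl should convert into benzylic chloride F2.
   - LiHMDS (THF, high dilution, −78 °C to rt) should then effect a base-induced 1,4-dehydrochlorination of the arylacetate (Gilch/Hofmann-type o-xylylene generation) to o-quinodimethane ester F3.
   - F3 undergoes the same tethered Diels–Alder reaction to tricyclic ester F4; C4 is still set by the tether, but C1 is expected as a mixture.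
   - NaIO4 gives sulfoxide ester F5; LDA (2.2 equiv) and bromide 21 alkylate the more basic α-sulfinyl site of the dianion to prenylated sulfoxide ester F6; Raney nickel gives monocyclic ester F7.
   - Only at this stage DBU (toluene, 80 °C) should equilibrate C1 to trans ester F8, in which both benzylic substituents can be pseudoaxial, away from the peri OTIPS group and H5.
   - LiBH4 reduces the aliphatic methyl ester to 24.

2. Step 14. Raney nickel may hydrogenate or isomerise the trisubstituted alkene, or desulfurisation may stall at the hindered ring-fusion carbon. Fallback, from 20 back to 25, with the alkene made after the sulfur is gone: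
   - The dianion of 20 is alkylated with tert-butyl(2-iodoethoxy)dimethylsilane instead of 21, giving silyloxyethyl sulfoxide F9.
   - Raney nickel, now with no alkene present, gives diol monosilyl ether F10.
   - Ac2O/pyridine gives acetate F11; CSA in MeOH removes only the primary TBS ether to give alcohol F12; Dess–Martin oxidation gives aldehyde F13.
   - Wittig olefination with isopropylidenetriphenylphosphorane (from i-PrPPh3I and KHMDS, −78 °C) gives 25.

3. Step 9. The arylmagnesium may be quenched by proton transfer from the acidic benzylic CH2, or aldehyde 12 may enolise or lose vinylthiolate (erosion of C11). Fallback, from 7 back to 15: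
   - Acid 7 is esterified (EtOH, EDC, DMAP) to ethyl ester F14.
   - Nozaki–Hiyama–Kishi coupling (CrCl2, NiCl2 cat., DMF, rt) with 12, which tolerates the ester and the acidic CH2 and is essentially non-basic, gives hydroxy ester F15.
   - F15 is lactonised (Ti(Oi-Pr)4 cat., toluene, 60 °C) to 15.

**Further compounds**
F1 | step 10 | methyl 2-{2-[(2R)-3-(ethenylsulfanyl)-1-hydroxy-2-methylpropyl]-6-[(triisopropylsilyl)oxy]-4-{[2-(trimethylsilyl)ethoxy]carbonyl}phenyl}acetate | COC(=O)Cc1c(C(O)[C@@H](C)CSC=C)cc(C(=O)OCC[Si](C)(C)C)cc1O[Si](C(C)C)(C(C)C)C(C)C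
F2 | step 10 | methyl 2-{2-[(2S)-1-chloro-3-(ethenylsulfanyl)-2-methylpropyl]-6-[(triisopropylsilyl)oxy]-4-{[2-(trimethylsilyl)ethoxy]carbonyl}phenyl}acetate | COC(=O)Cc1c(C(Cl)[C@@H](C)CSC=C)cc(C(=O)OCC[Si](C)(C)C)cc1O[Si](C(C)C)(C(C)C)C(C)C
F3 | step 10 | o-quinodimethane methyl ester (side chain outward, ester geometry not fixed) | COC(=O)C=C1C(O[Si](C(C)C)(C(C)C)C(C)C)=CC(C(=O)OCC[Si](C)(C)C)=C/C1=C\[C@@H](C)CSC=C
F4 | step 10 | methyl ester of 18 (C1 epimers) | COC(=O)C1CC2SC[C@H](C)[C@H]2c2cc(C(=O)OCC[Si](C)(C)C)cc(O[Si](C(C)C)(C(C)C)C(C)C)c21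
F5 | step 10 | S-oxide of F4 | COC(=O)C1CC2S(=O)C[C@H](C)[C@H]2c2cc(C(=O)OCC[Si](C)(C)C)cc(O[Si](C(C)C)(C(C)C)C(C)C)c21
F6 | step 10 | C12-prenylated sulfoxide ester | COC(=O)C1CC2S(=O)C(CC=C(C)C)[C@H](C)[C@H]2c2cc(C(=O)OCC[Si](C)(C)C)cc(O[Si](C(C)C)(C(C)C)C(C)C)c21
F7 | step 10 | 2-(trimethylsilyl)ethyl (8S)-5-(methoxycarbonyl)-8-[(2S)-6-methylhept-5-en-2-yl]-4-[(triisopropylsilyl)oxy]-5,6,7,8-tetrahydronaphthalene-2-carboxylate (C5 epimers) | COC(=O)C1CC[C@@H]([C@@H](C)CCC=C(C)C)c2cc(C(=O)OCC[Si](C)(C)C)cc(O[Si](C(C)C)(C(C)C)C(C)C)c21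
F8 | step 10 | trans diester, (5R,8S) isomer of F7 | COC(=O)[C@@H]1CC[C@@H]([C@@H](C)CCC=C(C)C)c2cc(C(=O)OCC[Si](C)(C)C)cc(O[Si](C(C)C)(C(C)C)C(C)C)c21
F9 | step 14 | C12-[2-(tert-butyldimethylsilyloxy)ethyl] sulfoxide | OC[C@@H]1CC2S(=O)C(CCO[Si](C)(C)C(C)(C)C)[C@H](C)[C@H]2c2cc(C(=O)OCC[Si](C)(C)C)cc(O[Si](C(C)C)(C(C)C)C(C)C)c21
F10 | step 14 | 2-(trimethylsilyl)ethyl (5R,8S)-8-[(2S)-5-(tert-butyldimethylsilyloxy)pentan-2-yl]-5-(hydroxymethyl)-4-[(triisopropylsilyl)oxy]-5,6,7,8-tetrahydronaphthalene-2-carboxylate | OC[C@@H]1CC[C@@H]([C@@H](C)CCCO[Si](C)(C)C(C)(C)C)c2cc(C(=O)OCC[Si](C)(C)C)cc(O[Si](C(C)C)(C(C)C)C(C)C)c21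
F11 | step 14 | acetate of F10 | CC(=O)OC[C@@H]1CC[C@@H]([C@@H](C)CCCO[Si](C)(C)C(C)(C)C)c2cc(C(=O)OCC[Si](C)(C)C)cc(O[Si](C(C)C)(C(C)C)C(C)C)c21
F12 | step 14 | 5-hydroxypentan-2-yl acetate (primary alcohol) | CC(=O)OC[C@@H]1CC[C@@H]([C@@H](C)CCCO)c2cc(C(=O)OCC[Si](C)(C)C)cc(O[Si](C(C)C)(C(C)C)C(C)C)c21
F13 | step 14 | 5-oxopentan-2-yl acetate (aldehyde) | CC(=O)OC[C@@H]1CC[C@@H]([C@@H](C)CCC=O)c2cc(C(=O)OCC[Si](C)(C)C)cc(O[Si](C(C)C)(C(C)C)C(C)C)c21
F14 | step 9 | ethyl 2-{2-iodo-6-[(triisopropylsilyl)oxy]-4-{[2-(trimethylsilyl)ethoxy]carbonyl}phenyl}acetate | CCOC(=O)Cc1c(I)cc(C(=O)OCC[Si](C)(C)C)cc1O[Si](C(C)C)(C(C)C)C(C)C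
F15 | step 9 | ethyl 2-{2-[(2R)-3-(ethenylsulfanyl)-1-hydroxy-2-methylpropyl]-6-[(triisopropylsilyl)oxy]-4-{[2-(trimethylsilyl)ethoxy]carbonyl}phenyl}acetate | CCOC(=O)Cc1c(C(O)[C@@H](C)CSC=C)cc(C(=O)OCC[Si](C)(C)C)cc1O[Si](C(C)C)(C(C)C)C(C)C
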